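**Retrosynthetic overview**
- The ring segment C4(CH3)=C5H–C6H2–C7H=C8(CHO) is a skipped (1,4-)diene: an E-trisubstituted alkene with its methyl group, a bis-allylic CH2 and an enal, all inside the cyclononadiene ring. This is the retron of a 1,4-hydrovinylation. Cutting C6–C7 and moving one H from the C4 methyl group to C7 opens the only ring to an acyclic isomer that carries a 2-substituted buta-1,3-diene and an α-substituted acrolein.
- The diene and the C2 carbinol come from a catalytic asymmetric isoprenylboration of a C2 aldehyde, itself made from a thioester.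
- C1 and C9 come from an iminium-catalysed syn Mukaiyama–Michael addition of a silyl ketene thioacetal to fumaraldehyde mono(dimethyl acetal). α-Methylenation then builds the acrolein.
- The side-chain stereocentre comes from a Negishi coupling to a β-substituted butenolide, an asymmetric copper hydride reduction, and lactone opening to thioester plus acetate.
- Ring order: one temporary lactone ring is opened in step 3. The nine-membered carbocycle, the only ring of the target, is closed in step 13.

Key step: step 13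

Remark: ring atoms are numbered C1 (bears the side chain), C2 (carbinol), C3, C4 (methyl), C5, C6 (CH2), C7, C8 (alkene carbon with CHO), C9 (CH–CHO), and these locants are also used for the acyclic precursors; the sense of induction of each chiral catalyst is assigned from the accepted model of its reaction class.

Step 1
Reactants: 1 4-bromofuran-2(5H)-one; 2 5-bromo-2-methylpent-2-ene
Product: 4 4-(4-methylpent-3-en-1-yl)furan-2(5H)-one, via homoprenylzinc bromide 3 (not isolated)
Conditions: 2, Zn dust, LiCl, THF, 40 °C; then 1, PdCl2(dppf) (3 mol%), THF, 50 °C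
Reagents that add atoms: none
Why: Negishi coupling; the vinylogous acyl bromide adds fast to zerovalent palladium, the bidentate ligand suppresses β-hydride elimination of the primary alkyl group, and the trisubstituted alkene is inert.

Step 2
Reactants: 4 4-(4-methylpent-3-en-1-yl)furan-2(5H)-one
Product: 5 (4S)-4-(4-methylpent-3-en-1-yl)oxolan-2-one
Conditions: CuCl2·2H2O (5 mol%), (R)-p-tol-BINAP (5 mol%), NaOt-Bu (20 mol%), PMHS, t-BuOH, toluene, 0 °C to 23 °C
Reagents that add atoms: none
Why: Asymmetric conjugate reduction by a ligated copper hydride (monovalent copper); the ligand selects the face of the β-carbon and sets the side-chain stereocentre as S, while the isolated alkene is not reduced.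

Step 3
Reactants: 5 (4S)-4-(4-methylpent-3-en-1-yl)oxolan-2-one
Product: 7 S-ethyl (3S)-3-(acetoxymethyl)-7-methyloct-6-enethioate, via hydroxy thioester 6 (not isolated)
Conditions: AlMe3, EtSH, CH2Cl2, 0 °C to 23 °C; then Ac2O, DMAP, 0 °C
Reagents that add atoms: ethanethiol CCS; acetic anhydride CC(=O)OC(C)=O
Why: Aluminium thiolate-mediated thiolysis of the lactone attacks only the acyl carbon, so the stereocentre is untouched, and capping the aluminium alkoxide in situ as the acetate of the target prevents relactonisation.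

Step 4
Reactants: 7 S-ethyl (3S)-3-(acetoxymethyl)-7-methyloct-6-enethioate
Product: 8 (2S)-2-[(1Z)-2-(ethylsulfanyl)-2-(trimethylsilyloxy)ethenyl]-6-methylhept-5-en-1-yl acetate
Conditions: LiN(i-Pr)2 (1.05 equiv), Me3SiCl (in situ), THF, −78 °C
Reagents that add atoms: chlorotrimethylsilane C[Si](C)(C)Cl
Why: Kinetic enolisation and O-silylation of the more acidic thioester through a cyclic deprotonation transition state should give the (Z)-silyl ketene thioacetal, and one equivalent of base with an internal quench spares the acetate.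

Step 5
Reactants: 8 (2S)-2-[(1Z)-2-(ethylsulfanyl)-2-(trimethylsilyloxy)ethenyl]-6-methylhept-5-en-1-yl acetate; 9 (2E)-4,4-dimethoxybut-2-enal
Product: 10 S-ethyl (2R,3S)-2-[(2S)-1-acetoxy-6-methylhept-5-en-2-yl]-3-(dimethoxymethyl)-5-oxopentanethioate
Conditions: (2R,5R)-5-benzyl-2-tert-butyl-3-methylimidazolidin-4-one·CCl3CO2H (20 mol%), H2O (2 equiv), CH2Cl2, −60 °C
Reagents that add atoms: none
Why: Iminium-catalysed enantioselective Mukaiyama–Michael addition; the catalyst shields one enal face and so sets the future C9, and the open transition state of the (Z)-ketene thioacetal gives the syn C1/C9 relationship, with water taking up the silyl group.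

Step 6
Reactants: 10 S-ethyl (2R,3S)-2-[(2S)-1-acetoxy-6-methylhept-5-en-2-yl]-3-(dimethoxymethyl)-5-oxopentanethioate
Product: 11 S-ethyl (2R,3R)-2-[(2S)-1-acetoxy-6-methylhept-5-en-2-yl]-3-(dimethoxymethyl)-4-formylpent-4-enethioate
Conditions: 37% aq. CH2O, pyrrolidine (10 mol%), EtCO2H (10 mol%), i-PrOH, 45 °C
Reagents that add atoms: formaldehyde C=O
Why: Amine/acid-catalysed Mannich condensation–elimination (α-methylenation of an α-unbranched aldehyde) builds the α-substituted acrolein; no stereocentre is α to a free aldehyde, so none can epimerise (the C9 descriptor changes only because priorities change).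

Step 7
Reactants: 11 S-ethyl (2R,3R)-2-[(2S)-1-acetoxy-6-methylhept-5-en-2-yl]-3-(dimethoxymethyl)-4-formylpent-4-enethioate
Product: 12 S-ethyl (2R,3R)-2-[(2S)-1-acetoxy-6-methylhept-5-en-2-yl]-3,4-bis(dimethoxymethyl)pent-4-enethioate
Conditions: HC(OMe)3, PPTS (5 mol%), MeOH, 23 °C
Reagents that add atoms: trimethyl orthoformate COC(OC)OC
Why: Acid-catalysed acetalisation with the orthoformate as water scavenger masks the enal, so that the aldehyde made next is the only free carbonyl electrophile.

Step 8
Reactants: 12 S-ethyl (2R,3R)-2-[(2S)-1-acetoxy-6-methylhept-5-en-2-yl]-3,4-bis(dimethoxymethyl)pent-4-enethioate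
Product: 13 (2S,3R,4R)-3-formyl-4,5-bis(dimethoxymethyl)-2-(4-methylpent-3-en-1-yl)hex-5-en-1-yl acetate
Conditions: Et3SiH, Pd/C (10 wt% Pd, 5 mol%), acetone, 23 °C
Reagents that add atoms: none
Why: Fukuyama reduction (insertion of zerovalent palladium into the C(O)–S bond, hydride transfer from silicon, reductive elimination) gives the aldehyde at neutral pH, so that acetate, acetals, the hindered alkenes and the α-stereocentre should survive.

Step 9
Reactants: 14 isoprene
Product: 16 4,4,5,5-tetramethyl-2-(2-methylidenebut-3-en-1-yl)-1,3,2-dioxaborolane, via isoprenylpotassium 15 (not isolated)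
Conditions: 2,2,6,6-tetramethylpiperidine, n-BuLi, KOt-Bu, THF, −78 °C; i-PrOBpin, −78 °C; HCl·Et2O
Reagents that add atoms: 2-isopropoxy-4,4,5,5-tetramethyl-1,3,2-dioxaborolane CC(C)OB1OC(C)(C)C(C)(C)O1
Why: Allylic metalation of the methyl group of isoprene by the potassium amide followed by electrophilic borylation gives the isoprenyl boronate.

Step 10
Reactants: 13 (2S,3R,4R)-3-formyl-4,5-bis(dimethoxymethyl)-2-(4-methylpent-3-en-1-yl)hex-5-en-1-yl acetate; 16 4,4,5,5-tetramethyl-2-(2-methylidenebut-3-en-1-yl)-1,3,2-dioxaborolane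
Product: 17 (2S,3R,4S)-3-[(2R)-1,1-dimethoxy-3-(dimethoxymethyl)but-3-en-2-yl]-4-hydroxy-6-methylidene-2-(4-methylpent-3-en-1-yl)oct-7-en-1-yl acetate
Conditions: (S)-TRIP phosphoric acid (10 mol%), 4 Å MS, toluene, −30 °C; aq. NaHCO3
Reagents that add atoms: none
Why: Chiral phosphoric acid-catalysed allylboration through a closed chair transition state adds the whole C3–C6 diene unit, and the catalyst selects the aldehyde face and sets the C2 carbinol as S over the weak bias of the α-stereocentre.

Step 11
Reactants: 17 (2S,3R,4S)-3-[(2R)-1,1-dimethoxy-3-(dimethoxymethyl)but-3-en-2-yl]-4-hydroxy-6-methylidene-2-(4-methylpent-3-en-1-yl)oct-7-en-1-yl acetate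
Product: 18 (2S,3R,4S)-3-[(2R)-1,1-dimethoxy-3-(dimethoxymethyl)but-3-en-2-yl]-6-methylidene-2-(4-methylpent-3-en-1-yl)-4-(triethylsilyloxy)oct-7-en-1-yl acetate
Conditions: Et3SiCl, imidazole, DMF, 0 °C to 23 °C
Reagents that add atoms: chlorotriethylsilane CC[Si](Cl)(CC)CC
Why: Base-mediated O-silylation under non-acidic conditions blocks the γ-hydroxy group before it can transacetalise with the C9 acetal.

Step 12
Reactants: 18 (2S,3R,4S)-3-[(2R)-1,1-dimethoxy-3-(dimethoxymethyl)but-3-en-2-yl]-6-methylidene-2-(4-methylpent-3-en-1-yl)-4-(triethylsilyloxy)oct-7-en-1-yl acetate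
Product: 19 (2S,3R,4S)-3-[(2R)-3-formyl-1,1-dimethoxybut-3-en-2-yl]-6-methylidene-2-(4-methylpent-3-en-1-yl)-4-(triethylsilyloxy)oct-7-en-1-yl acetate
Conditions: SiO2, 10% aq. oxalic acid, CH2Cl2, 23 °C
Reagents that add atoms: water O
Why: Chemoselective acetal hydrolysis; the allylic acetal ionises to a conjugated oxocarbenium ion far faster than the hindered saturated acetal, so only the enal is released while the silyl ether stays.

Step 13
Reactants: 19 (2S,3R,4S)-3-[(2R)-3-formyl-1,1-dimethoxybut-3-en-2-yl]-6-methylidene-2-(4-methylpent-3-en-1-yl)-4-(triethylsilyloxy)oct-7-en-1-yl acetate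
Product: 20 (2S)-2-[(1R,2S,4E,7E,9R)-9-(dimethoxymethyl)-8-formyl-4-methyl-2-(triethylsilyloxy)cyclonona-4,7-dien-1-yl]-6-methylhept-5-en-1-yl acetate
Conditions: CoBr2(dppp) (10 mol%), Zn (30 mol%), NaB[3,5-(CF3)2C6H3]4 (15 mol%), CH2Cl2, slow addition of 19 to 0.005 M, 23 °C
Reagents that add atoms: none
Why: Proposed new method: a cationic monovalent cobalt–diphosphine fragment should bind the s-cis buta-1,3-diene (η4) and the C=C bond of the α-substituted acrolein of the same molecule, join the unsubstituted diene terminus (C6) to the acrolein CH2 (C7) by oxidative cyclisation to a σ-enolate/η3-allyl cobaltacycle (trivalent cobalt), lose a β-hydride from C7 and deliver it by reductive elimination to the former exocyclic CH2 of the diene, which is an intramolecular 1,4-hydrovinylation in which no atom is lost. The closest known reaction type is the intermolecular cobalt-catalysed 1,4-hydrovinylation (heterodimerisation) of 2-substituted 1,3-dienes with acrylates to skipped 2,5-dienoates; the enal partner and the closure of a medium ring are what is new. The nine-membered ring is closed in an endo mode inside the coordination sphere, both π systems sitting on one metal, so that ring closure can compete with oligomerisation under dilution. No stereocentre is formed and the four existing ones are not touched (C9 carries an acetal, not an aldehyde); of the two alkene geometries, the s-cis η4-diene gives an anti-η3-allyl so that the new methyl group and C6 end cis on C4=C5 (ring bonds trans, 4E), and at C7=C8 only the cis ring alkene (CHO trans to C6, 7E) fits a nine-membered ring that already holds a trans alkene. The step needs chemoselectivity (only the conjugated diene and the single electron-poor alkene bind, the trisubstituted side-chain alkene is inert), regioselectivity for the unhindered diene terminus over the exocyclic CH2 (which would give an eight-membered ring) and hydrovinylation over the type 2 Diels–Alder reaction; the substituent on the internal diene carbon, the α-branch of the acrolein that places cobalt on the enolate carbon, and room temperature without a strong Lewis acid should secure them.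

Step 14
Reactants: 20 (2S)-2-[(1R,2S,4E,7E,9R)-9-(dimethoxymethyl)-8-formyl-4-methyl-2-(triethylsilyloxy)cyclonona-4,7-dien-1-yl]-6-methylhept-5-en-1-yl acetate
Product: 21 (2S)-2-[(1R,2S,4E,7E,9R)-8,9-diformyl-2-hydroxy-4-methylcyclonona-4,7-dien-1-yl]-6-methylhept-5-en-1-yl acetate (target)
Conditions: 48% aq. HF/MeCN (1:19), 0 °C
Reagents that add atoms: water O
Why: Acidic fluoride cleaves the triethylsilyl ether and hydrolyses the remaining dimethyl acetal in one operation; the C2 hydroxyl and the C9 formyl group are trans on the ring, so no lactol forms, and the cold, base-free medium should leave C9 and the acetate intact.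

**Compound list**
1 | 4-bromofuran-2(5H)-one | O=C1C=C(Br)CO1 | starting material
2 | 5-bromo-2-methylpent-2-ene | CC(C)=CCCBr | starting material
3 | (4-methylpent-3-en-1-yl)zinc bromide | CC(C)=CCC[Zn]Br | intermediate
4 | 4-(4-methylpent-3-en-1-yl)furan-2(5H)-one | O=C1C=C(CCC=C(C)C)CO1 | intermediate
5 | (4S)-4-(4-methylpent-3-en-1-yl)oxolan-2-one | O=C1C[C@H](CCC=C(C)C)CO1 | intermediate
6 | S-ethyl (3S)-3-(hydroxymethyl)-7-methyloct-6-enethioate (present as its dimethylaluminium alkoxide) | OC[C@@H](CCC=C(C)C)CC(=O)SCC | intermediate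
7 | S-ethyl (3S)-3-(acetoxymethyl)-7-methyloct-6-enethioate | CC(=O)OC[C@@H](CCC=C(C)C)CC(=O)SCC | intermediate
8 | (2S)-2-[(1Z)-2-(ethylsulfanyl)-2-(trimethylsilyloxy)ethenyl]-6-methylhept-5-en-1-yl acetate | CC(=O)OC[C@@H](CCC=C(C)C)/C=C(\SCC)O[Si](C)(C)C | intermediate
9 | (2E)-4,4-dimethoxybut-2-enal | COC(OC)/C=C/C=O | starting material
10 | S-ethyl (2R,3S)-2-[(2S)-1-acetoxy-6-methylhept-5-en-2-yl]-3-(dimethoxymethyl)-5-oxopentanethioate | CC(=O)OC[C@@H](CCC=C(C)C)[C@H]([C@@H](C(OC)OC)CC=O)C(=O)SCC | intermediate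
11 | S-ethyl (2R,3R)-2-[(2S)-1-acetoxy-6-methylhept-5-en-2-yl]-3-(dimethoxymethyl)-4-formylpent-4-enethioate | CC(=O)OC[C@@H](CCC=C(C)C)[C@H]([C@@H](C(OC)OC)C(=C)C=O)C(=O)SCC | intermediate
12 | S-ethyl (2R,3R)-2-[(2S)-1-acetoxy-6-methylhept-5-en-2-yl]-3,4-bis(dimethoxymethyl)pent-4-enethioate | CC(=O)OC[C@@H](CCC=C(C)C)[C@H]([C@@H](C(OC)OC)C(=C)C(OC)OC)C(=O)SCC | intermediate
13 | (2S,3R,4R)-3-formyl-4,5-bis(dimethoxymethyl)-2-(4-methylpent-3-en-1-yl)hex-5-en-1-yl acetate | CC(=O)OC[C@@H](CCC=C(C)C)[C@H]([C@@H](C(OC)OC)C(=C)C(OC)OC)C=O | intermediate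
14 | isoprene | CC(=C)C=C | starting material
15 | (2-methylidenebut-3-en-1-yl)potassium | [K+].[CH2-]C(=C)C=C | intermediate
16 | 4,4,5,5-tetramethyl-2-(2-methylidenebut-3-en-1-yl)-1,3,2-dioxaborolane | C=CC(=C)CB1OC(C)(C)C(C)(C)O1 | intermediate
17 | (2S,3R,4S)-3-[(2R)-1,1-dimethoxy-3-(dimethoxymethyl)but-3-en-2-yl]-4-hydroxy-6-methylidene-2-(4-methylpent-3-en-1-yl)oct-7-en-1-yl acetate | CC(=O)OC[C@@H](CCC=C(C)C)[C@H]([C@@H](C(OC)OC)C(=C)C(OC)OC)[C@@H](O)CC(=C)C=C | intermediate
18 | triethylsilyl ether of 17 | CC(=O)OC[C@@H](CCC=C(C)C)[C@H]([C@@H](C(OC)OC)C(=C)C(OC)OC)[C@@H](O[Si](CC)(CC)CC)CC(=C)C=C | intermediate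
19 | (2S,3R,4S)-3-[(2R)-3-formyl-1,1-dimethoxybut-3-en-2-yl]-6-methylidene-2-(4-methylpent-3-en-1-yl)-4-(triethylsilyloxy)oct-7-en-1-yl acetate | CC(=O)OC[C@@H](CCC=C(C)C)[C@H]([C@@H](C(OC)OC)C(=C)C=O)[C@@H](O[Si](CC)(CC)CC)CC(=C)C=C | intermediate
20 | (2S)-2-[(1R,2S,4E,7E,9R)-9-(dimethoxymethyl)-8-formyl-4-methyl-2-(triethylsilyloxy)cyclonona-4,7-dien-1-yl]-6-methylhept-5-en-1-yl acetate | CC(=O)OC[C@@H](CCC=C(C)C)[C@H]1[C@@H](O[Si](CC)(CC)CC)C/C(C)=C/C/C=C(/C=O)[C@@H]1C(OC)OC | intermediate
21 | (2S)-2-[(1R,2S,4E,7E,9R)-8,9-diformyl-2-hydroxy-4-methylcyclonona-4,7-dien-1-yl]-6-methylhept-5-en-1-yl acetate | CC(=O)OC[C@@H](CCC=C(C)C)[C@H]1[C@@H](O)C/C(C)=C/C/C=C(/C=O)[C@@H]1C=O | target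

Total step count: 14. Longest linear sequence: 13 (steps 1–8 and 10–14).

**Steps most likely to fail**

**Step 13.** Ring closure may be lost in three ways: coupling at the exocyclic diene CH2, cycloaddition of diene and enal, or oligomerisation.
- The fallback sets out from 19 and comes back at 21. It is a classical sulfone-anion ring closure of the same C6–C7 bond.
- Benzenesulfinic acid is added to the enal and the aldehyde is acetalised in the same pot (PhSO2Na, AcOH, MeOH, then HC(OMe)3, PPTS). This gives the β-sulfonyl acetal F1.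
- Iron-catalysed 1,4-hydroboration of the diene (FeCl2, iminopyridine ligand, Mg, pinacolborane) gives the (E)-allylboronate F2.
- NaBO3 oxidises it to the (E)-allylic alcohol F3, and MsCl, LiCl and collidine convert that into the allylic chloride F4.
- LiN(SiMe3)2 under high dilution alkylates the α-sulfonyl carbanion intramolecularly to the cyclic sulfone F5.
- Aqueous HF in MeCN gives the hydroxy dialdehyde sulfone F6, and Et3N eliminates benzenesulfinate to 21.

**Step 5.** Addition of the hindered β-branched ketene thioacetal may be slow, and the existing stereocentre may work against the catalyst, which would erode the facial and syn selectivity.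
- The fallback sets out from 5 and comes back at 12. It forms the C1–C9 bond on the intact lactone, where the ring fixes the ketene acetal geometry and forces attack anti to the side chain.
- LiN(i-Pr)2 and Me3SiCl give the cyclic silyl ketene acetal F7.
- The same iminium catalysis with 9 gives the lactone aldehyde F8.
- α-Methylenation gives the lactone enal F9, and acetalisation gives the lactone bis-acetal F10.
- Opening with AlMe3/EtSH followed by Ac2O gives 12.

**Step 10.** Catalyst control over the hindered, α-branched aldehyde may be insufficient, and the free γ-hydroxy acetal may cyclise during work-up.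
- The fallback sets out from 13 and comes back at 17. It separates carbon–carbon bond formation from stereocontrol.
- A Barbier reaction (In, 2-(bromomethyl)buta-1,3-diene, THF) gives the C2-epimeric alcohols F11.
- Dess–Martin oxidation gives the ketone F12.
- Corey–Bakshi–Shibata reduction ((R)-Me-oxazaborolidine, BH3·SMe2) gives 17 under reagent control.

**Further compounds**
F1 | step 13 | β-sulfonyl acetal (C8 epimers) | CC(=O)OC[C@@H](CCC=C(C)C)[C@H]([C@@H](C(OC)OC)C(CS(=O)(=O)c1ccccc1)C(OC)OC)[C@@H](O[Si](CC)(CC)CC)CC(=C)C=C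
F2 | step 13 | (E)-allylboronate | CC(=O)OC[C@@H](CCC=C(C)C)[C@H]([C@@H](C(OC)OC)C(CS(=O)(=O)c1ccccc1)C(OC)OC)[C@@H](O[Si](CC)(CC)CC)C/C(C)=C/CB1OC(C)(C)C(C)(C)O1
F3 | step 13 | (E)-allylic alcohol | CC(=O)OC[C@@H](CCC=C(C)C)[C@H]([C@@H](C(OC)OC)C(CS(=O)(=O)c1ccccc1)C(OC)OC)[C@@H](O[Si](CC)(CC)CC)C/C(C)=C/CO
F4 | step 13 | (E)-allylic chloride | CC(=O)OC[C@@H](CCC=C(C)C)[C@H]([C@@H](C(OC)OC)C(CS(=O)(=O)c1ccccc1)C(OC)OC)[C@@H](O[Si](CC)(CC)CC)C/C(C)=C/CCl
F5 | step 13 | cyclic sulfone (C7 and C8 epimers) | CC(=O)OC[C@@H](CCC=C(C)C)[C@H]1[C@@H](O[Si](CC)(CC)CC)C/C(C)=C/CC(S(=O)(=O)c2ccccc2)C(C(OC)OC)[C@@H]1C(OC)OC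
F6 | step 13 | hydroxy dialdehyde sulfone | CC(=O)OC[C@@H](CCC=C(C)C)[C@H]1[C@@H](O)C/C(C)=C/CC(S(=O)(=O)c2ccccc2)C(C=O)[C@@H]1C=O
F7 | step 5 | cyclic silyl ketene acetal of 5 | C[Si](C)(C)OC1=C[C@H](CCC=C(C)C)CO1
F8 | step 5 | lactone aldehyde | O=C1[C@@H]([C@@H](C(OC)OC)CC=O)[C@H](CCC=C(C)C)CO1
F9 | step 5 | lactone enal | O=C1[C@@H]([C@@H](C(OC)OC)C(=C)C=O)[C@H](CCC=C(C)C)CO1
F10 | step 5 | lactone bis-acetal | O=C1[C@@H]([C@@H](C(OC)OC)C(=C)C(OC)OC)[C@H](CCC=C(C)C)CO1
F11 | step 10 | C2-epimeric alcohols | CC(=O)OC[C@@H](CCC=C(C)C)[C@H]([C@@H](C(OC)OC)C(=C)C(OC)OC)C(O)CC(=C)C=C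
F12 | step 10 | C2 ketone | CC(=O)OC[C@@H](CCC=C(C)C)[C@H]([C@@H](C(OC)OC)C(=C)C(OC)OC)C(=O)CC(=C)C=C
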